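**Retrosynthetic overview**
1. Target 12, (12R,13E)-labda-7,13-diene-12,15-diyl diacetate, is traced back to mono-acetate 11 by acetylation of the C12 carbinol; the C15 acetate and the (E)-C13=C14 alkene arrive ready-made in the C5 enal 8.
2. Key disconnection C11–C12: redox-active ester 7 and the aldehyde carbon of 8, two acceptors, are joined reductively by a chiral Cr(II) complex (decarboxylation, C11 radical, alkylchromium: polarity reversal); this one step completes the C20 skeleton and sets C12.
3. Enabling feature: C11, the CH2 on C9 of ring B, is the α-carbon of the γ-lactone carbonyl of (+)-sclareolide 1, so that carbonyl can leave as CO2 and expose C11; C12 is a secondary allylic carbinol flanked by the α-methyl C13=C14 alkene, the retron of 1,2-addition to an α-methyl enal.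
4. Rings: none is formed; rings A and B with C5, C9 and C10 come intact from 1, whose lactone ring is opened and dehydrated to the C7=C8 alkene before the coupling.

Key step: step 4

Assumption: (2E)-4-acetoxy-2-methylbut-2-enal 8, the C5 aldehyde of industrial vitamin A manufacture, is treated as a purchased starting material.
Assumption: the (R)-configured oxazoline sulfonamide ligand is taken to direct C11 to the Re face of aldehyde 8; should a model run show the opposite sense, its enantiomer from L-valinol is used in the same way.

**Step 1**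
Reactants: 1 (+)-sclareolide
Product: 3 methyl 13,14,15,16-tetranorlabd-7-en-12-oate, via 8α-hydroxy methyl ester 2 (not isolated)
Conditions: conc. H2SO4 (0.2 equiv), dry MeOH, 40 °C; AgNO3–SiO2 chromatography
Reagents that add atoms: methanol, CO
Why: Acid-catalysed methanolysis of the γ-lactone (Fischer-type transesterification) should give tertiary alcohol 2, and E1 dehydration through the C8 cation should lose the axial 7α-H to give the trisubstituted C7=C8 alkene, while the solvent methanol keeps the carboxyl as its ester so that it cannot close back onto C8; C5, C9 and C10 are not touched.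

**Step 2**
Reactants: 3 methyl 13,14,15,16-tetranorlabd-7-en-12-oate
Product: 5 13,14,15,16-tetranorlabd-7-en-12-oic acid, via lithium carboxylate 4 (not isolated)
Conditions: LiOH·H2O (3 equiv), THF/MeOH/H2O, 50 °C; then 1 M HCl to pH 4, 0 °C
Reagents that add atoms: lithium hydroxide, [Li+].[OH-]
Why: Saponification (BAc2 ester hydrolysis) of the unhindered methyl ester followed by cold acidification only to pH 4 should free the γ,δ-unsaturated acid without protonating C7=C8 and so without re-forming the lactone.

**Step 3**
Reactants: 5 13,14,15,16-tetranorlabd-7-en-12-oic acid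
Product: 7 4,5,6,7-tetrachloro-1,3-dioxoisoindolin-2-yl 13,14,15,16-tetranorlabd-7-en-12-oate, via O-acylisourea 6 (not isolated)
Conditions: N-hydroxytetrachlorophthalimide (1.05 equiv), DIC (1.1 equiv), DMAP (5 mol %), CH2Cl2, rt; short silica plug
Reagents that add atoms: N-hydroxytetrachlorophthalimide, ON1C(=O)c2c(Cl)c(Cl)c(Cl)c(Cl)c2C1=O; N,N'-diisopropylcarbodiimide, CC(C)N=C=NC(C)C (its atoms stay only in intermediate 6)
Why: Steglich-type carbodiimide esterification through O-acylisourea 6 should give the redox-active ester under neutral conditions that leave the alkene and the C9 centre, which is not α to the carbonyl, untouched.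

**Step 4**
Reactants: 7 4,5,6,7-tetrachloro-1,3-dioxoisoindolin-2-yl 13,14,15,16-tetranorlabd-7-en-12-oate; 8 (2E)-4-acetoxy-2-methylbut-2-enal
Product: 11 (12R,13E)-12-hydroxylabda-7,13-dien-15-yl acetate, via alkylchromium(III) species 9 (not isolated), via chromium(III) alkoxide 10 (not isolated)
Conditions: CrCl2 (3.0 equiv), (R)-N-[2-(4-isopropyl-4,5-dihydrooxazol-2-yl)-6-methylphenyl]methanesulfonamide (3.3 equiv), Et3N (3.3 equiv), THF, rt, 1 h; then 8 (1.5 equiv) and slow addition of 7, 0 °C → rt; aq. Rochelle salt work-up
Reagents that add atoms: chromium(II) chloride, [Cr+2].[Cl-].[Cl-] (its atoms stay only in intermediates 9 and 10)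
Why: Proposed new method: the Cr(II) sulfonamide complex should reduce ester 7 by inner-sphere electron transfer, the radical anion loses tetrachlorophthalimide anion and CO2, and a second Cr(II) captures the primary C11 radical as alkylchromium(III) 9, which adds 1,2 to the chromium-bound carbonyl of enal 8 to give alkoxide 10, so that two acceptor carbons are joined by polarity reversal. The closest known reaction types are the Cr(II)-mediated decarboxylative Nozaki–Hiyama–Kishi-type addition of redox-active esters to aldehydes (without chiral ligand) and the asymmetric Nozaki–Hiyama–Kishi addition of alkenyl- and allylchromium(III) reagents carrying this class of oxazoline sulfonamide ligand; new is their combination on an unstabilised primary alkylchromium. No ring is closed. The one new stereocentre, C12, is set under reagent control: the N,N-bound ligand leaves one face of the cis-coordinated aldehyde open, so that C11 is delivered to the Re face (12R), and the remote C9 centre is expected to contribute little. The step needs capture of the homoallylic C11 radical before 3-exo closure onto C8 (the cyclopropylcarbinyl path to ring-expanded products), which the stoichiometric Cr(II) concentration and the slow addition of 7 should secure, and 1,2- rather than 1,4-addition, which the hard C–Cr(III) bond and the α-methyl group of 8 should secure. The C15 acetate, the C7=C8 alkene and the (E)-C13=C14 alkene are inert to Cr(II) and to the alkylchromium.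

**Step 5**
Reactants: 11 (12R,13E)-12-hydroxylabda-7,13-dien-15-yl acetate
Product: 12 (12R,13E)-labda-7,13-diene-12,15-diyl diacetate
Conditions: Ac2O (1.5 equiv), pyridine (3 equiv), DMAP (5 mol %), CH2Cl2, 0 °C → rt
Reagents that add atoms: acetic anhydride, CC(=O)OC(C)=O
Why: DMAP-catalysed O-acylation (nucleophilic acyl-transfer catalysis) of the secondary allylic alcohol takes place at oxygen, so C12 keeps its configuration and the allylic system is not ionised under these basic conditions.

**Compound list**
1 | (+)-sclareolide, (3aR,5aS,9aS,9bR)-3a,6,6,9a-tetramethyldecahydronaphtho[2,1-b]furan-2(1H)-one | O=C1C[C@H]2[C@](C)(O1)CC[C@H]3C(C)(C)CCC[C@]23C | starting material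
2 | methyl 2-[(1R,2R,4aS,8aS)-2-hydroxy-2,5,5,8a-tetramethyldecahydronaphthalen-1-yl]acetate (8α-hydroxy methyl ester) | COC(=O)C[C@H]1[C@](C)(O)CC[C@H]2C(C)(C)CCC[C@]12C | intermediate
3 | methyl 2-[(1S,4aS,8aS)-2,5,5,8a-tetramethyl-1,4,4a,5,6,7,8,8a-octahydronaphthalen-1-yl]acetate (methyl 13,14,15,16-tetranorlabd-7-en-12-oate) | COC(=O)C[C@H]1C(C)=CC[C@H]2C(C)(C)CCC[C@]12C | intermediate
4 | lithium 2-[(1S,4aS,8aS)-2,5,5,8a-tetramethyl-1,4,4a,5,6,7,8,8a-octahydronaphthalen-1-yl]acetate | [Li+].[O-]C(=O)C[C@H]1C(C)=CC[C@H]2C(C)(C)CCC[C@]12C | intermediate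
5 | 2-[(1S,4aS,8aS)-2,5,5,8a-tetramethyl-1,4,4a,5,6,7,8,8a-octahydronaphthalen-1-yl]acetic acid (13,14,15,16-tetranorlabd-7-en-12-oic acid) | OC(=O)C[C@H]1C(C)=CC[C@H]2C(C)(C)CCC[C@]12C | intermediate
6 | N,N'-diisopropyl-O-acylisourea of acid 5 | CC(C)NC(=NC(C)C)OC(=O)C[C@H]1C(C)=CC[C@H]2C(C)(C)CCC[C@]12C | intermediate
7 | 4,5,6,7-tetrachloro-1,3-dioxoisoindolin-2-yl ester of acid 5 (redox-active ester) | O=C(C[C@H]1C(C)=CC[C@H]2C(C)(C)CCC[C@]12C)ON1C(=O)c2c(Cl)c(Cl)c(Cl)c(Cl)c2C1=O | intermediate
8 | (2E)-4-acetoxy-2-methylbut-2-enal, (2E)-3-methyl-4-oxobut-2-en-1-yl acetate | CC(=O)OC/C=C(\C)C=O | starting material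
9 | dichloro(drim-7-en-11-yl)chromium(III), drawn without the sulfonamide ligand and THF | Cl[Cr](Cl)C[C@H]1C(C)=CC[C@H]2C(C)(C)CCC[C@]12C | intermediate
10 | chromium(III) alkoxide of 11, drawn without the sulfonamide ligand and THF | CC(=O)OC/C=C(\C)[C@@H](C[C@H]1C(C)=CC[C@H]2C(C)(C)CCC[C@]12C)O[Cr](Cl)Cl | intermediate
11 | (2E,4R)-4-hydroxy-3-methyl-5-[(1S,4aS,8aS)-2,5,5,8a-tetramethyl-1,4,4a,5,6,7,8,8a-octahydronaphthalen-1-yl]pent-2-en-1-yl acetate, (12R,13E)-12-hydroxylabda-7,13-dien-15-yl acetate | CC(=O)OC/C=C(\C)[C@@H](C[C@H]1C(C)=CC[C@H]2C(C)(C)CCC[C@]12C)O | intermediate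
12 | (2E,4R)-4-acetoxy-3-methyl-5-[(1S,4aS,8aS)-2,5,5,8a-tetramethyl-1,4,4a,5,6,7,8,8a-octahydronaphthalen-1-yl]pent-2-en-1-yl acetate, (12R,13E)-labda-7,13-diene-12,15-diyl diacetate | CC(=O)OC/C=C(\C)[C@@H](C[C@H]1C(C)=CC[C@H]2C(C)(C)CCC[C@]12C)OC(C)=O | target

**Step count and risks**
Total step count: 5. Longest linear sequence: 5 steps (1 → 12); aldehyde 8 is used as purchased.

Steps most likely to fail:

Step 4 (proposed new method). Risk: poor facial discrimination at the chromium-bound aldehyde, because ligand control is unproven for an unstabilised alkylchromium; a second risk is consumption of the enal by chromium(II)-induced reductive dimerisation before the alkylchromium is formed. Fallback (known chemistry only, a polar organozinc addition in place of the radical–chromium coupling): it sets out from acid 5 and comes back at 11. Carbodiimide coupling of 5 with N-hydroxypyridine-2-thione (DIC, DMAP, CH2Cl2, dark, through 6) should give the Barton ester 2-thioxopyridin-1(2H)-yl 13,14,15,16-tetranorlabd-7-en-12-oate F1. Irradiation of F1 with a tungsten lamp in the presence of iodoform (Barton decarboxylative iodination) should give 11-iododrim-7-ene F2. Iodine–zinc exchange (neat Et2Zn, cat. CuI, 50 °C, then removal of iodoethane and excess Et2Zn in vacuo) should give bis(drim-7-en-11-yl)zinc F3. Addition of F3 to aldehyde 8, promoted by Ti(OiPr)4 and catalysed by (1S,2S)-N,N'-bis(trifluoromethylsulfonyl)cyclohexane-1,2-diamine (toluene, −20 °C), is the established catalytic asymmetric dialkylzinc addition to α-branched enals. It should give the metal alkoxide of 11, drawn as its (drim-7-en-11-yl)zinc alkoxide F4, by Re-face attack (by analogy with the known sense of this ligand), and aqueous work-up then gives 11.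

Step 1. Risk: regiochemical scatter in the proton loss from the C8 cation (C7–H against C17–H and C9–H), together with acid-induced reversion to the lactone. Fallback: it sets out from 1 and comes back at 3. Saponification of 1 (KOH, MeOH, reflux) should give potassium 8α-hydroxy-13,14,15,16-tetranorlabdan-12-oate F5, and O-methylation of the salt (MeI, DMF) should give hydroxy ester 2, now isolated. SOCl2/pyridine at −78 °C should convert 2 into the C8 chlorosulfite of 2 F6, which undergoes E2 elimination through the freely rotating C17 methyl group anti to the equatorial leaving group to give the exocyclic isomer methyl 13,14,15,16-tetranorlabd-8(17)-en-12-oate F7. Cobalt(salen)/phenylsilane hydrogen-atom-transfer isomerisation should then move the double bond into the ring on the less hindered C7 side to give 3.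

Step 2. Risk: re-closure of the lactone by protonation of C7=C8 during the acidic work-up or on silica, the reverse of step 1. Fallback: it sets out from 3 and comes back at 7. Anhydrous ester cleavage with potassium trimethylsilanolate (THF, rt) should give potassium 13,14,15,16-tetranorlabd-7-en-12-oate F8. F8 is esterified directly, without aqueous acid, with N-hydroxytetrachlorophthalimide, DIC and one equivalent of Et3N·HCl in CH2Cl2 (acid 5 is present only transiently in the non-acidic medium and reacts on through 6) to give 7.

**Further compounds**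
F1 | step 4 | 2-thioxopyridin-1(2H)-yl 13,14,15,16-tetranorlabd-7-en-12-oate (Barton ester) | S=c1ccccn1OC(=O)C[C@H]1C(C)=CC[C@H]2C(C)(C)CCC[C@]12C
F2 | step 4 | 11-iododrim-7-ene, (1S,4aS,8aS)-1-(iodomethyl)-2,5,5,8a-tetramethyl-1,4,4a,5,6,7,8,8a-octahydronaphthalene | IC[C@H]1C(C)=CC[C@H]2C(C)(C)CCC[C@]12C
F3 | step 4 | bis(drim-7-en-11-yl)zinc | [Zn](C[C@H]1C(C)=CC[C@H]2C(C)(C)CCC[C@]12C)C[C@H]1C(C)=CC[C@H]2C(C)(C)CCC[C@]12C
F4 | step 4 | (drim-7-en-11-yl)zinc alkoxide of 11 | CC(=O)OC/C=C(\C)[C@@H](C[C@H]1C(C)=CC[C@H]2C(C)(C)CCC[C@]12C)O[Zn]C[C@H]1C(C)=CC[C@H]2C(C)(C)CCC[C@]12C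
F5 | step 1 | potassium 8α-hydroxy-13,14,15,16-tetranorlabdan-12-oate | [K+].[O-]C(=O)C[C@H]1[C@](C)(O)CC[C@H]2C(C)(C)CCC[C@]12C
F6 | step 1 | C8 chlorosulfite of 2 | COC(=O)C[C@H]1[C@](C)(OS(Cl)=O)CC[C@H]2C(C)(C)CCC[C@]12C
F7 | step 1 | methyl 13,14,15,16-tetranorlabd-8(17)-en-12-oate | COC(=O)C[C@H]1C(=C)CC[C@H]2C(C)(C)CCC[C@]12C
F8 | step 2 | potassium 13,14,15,16-tetranorlabd-7-en-12-oate | [K+].[O-]C(=O)C[C@H]1C(C)=CC[C@H]2C(C)(C)CCC[C@]12C
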